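## The problem

Target 24 is a phenylcoumaran neolignan: a 2,3-dihydrobenzofuran whose fused arene (ring A) carries a methoxy group at C7 and an (E)-propenoic acid at C5, whose C2 carries a 4-hydroxy-3,5-dimethoxyphenyl group (ring B) and whose C3 carries a hydroxymethyl group. The only stereocentres are the adjacent C2 (S) and C3 (R), trans to each other, and nothing else in the molecule can relay chirality to them, so the absolute configuration has to come from a reagent or catalyst. The two centres are not equivalent: C2 is a benzylic ether carbon para to a phenol and can be re-formed or epimerised through a quinone methide or benzylic cation under the influence of C3, whereas C3, once made, cannot be corrected from C2. The same para-hydroxybenzyl ether makes the free phenol sensitive to strong acid and hot base, the propenoic acid double bond rules out any late hydrogenation, and three electron-rich arenes rule out harsh oxidants. The skeleton must be assembled from ring A, ring B and the three-carbon unit C2–C3–CH2OH through two aryl–C(sp3) bonds and one aryl–O bond. The feature that opens a short route is that C2 and C3 are neighbouring carbons that each bear exactly one arene (ring B on C2, ring A through C3a on C3), with oxygen on C2 and a CH2O arm on C3. This is the pattern left when two aryl groups are added across the alkene of an (E)-3-oxypropenyl boron compound, the boron marking the place of the future O1. O1 can then be joined to C7a because that carbon lies para to C5, where an electron-withdrawing precursor of the side chain can activate a leaving group.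

## Retrosynthesis

**24 from 23.** Only the two Si–O bonds are cut: the phenol of ring B and the primary alcohol are both carried as triisopropylsilyl ethers in 23. A benzyl ether on the phenol would have to be hydrogenolysed before the alkene exists, which adds a step and exposes the free phenol to the later condensation. Two identical silyl groups fall in one fluoride treatment at the very end. The forward step must cleave an aryl and a primary alkyl silyl ether without opening the C2–O1 bond.

**23 from 21, and 21 from 19.** The Cα=Cβ bond of the propenoic acid is cut (Knoevenagel–Doebner condensation of aldehyde 21), and the aldehyde is carried as the nitrile of 19. A Heck reaction on a C5 bromide would be shorter, but the only bromide of ring A is needed as the electrophile of the key step. A nitrile is also the one formyl precursor that activates C7a for ring closure while ignoring boron ate complexes and palladium. The forward reactions are a single hydride addition to the nitrile and an (E)-selective condensation.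

**19 from 18.** The aryl–oxygen bond O1–C7a is cut, which opens the ring to the fluoro alcohol 18. The neighbouring cut, O1–C2, would require displacement or ionisation at C2 and would discard the configuration that the key step delivers. Displacement of fluoride at the arene touches neither stereocentre. The forward reaction asks the C2 alkoxide to attack the C–F carbon (ortho to the side chain, para to the nitrile) faster than any silyl transfer.

**18 from 17.** The C–O bond at the future C2 is traded for a C–B bond, since oxidation of a boronic ester is stereoretentive. 17 is the direct product of the key step.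

**17 from 7, 15 and 14 (through borate 16).** Two bonds are cut at once: C2–aryl (ring B) and C3–C3a. This reduces 17 to an (E)-alkenyl boronic ester 7, the ring B aryllithium 15 and the ring A bromide 14, and creates both stereocentres in one catalytic step. Cutting C2–C3 instead (an aldol construction) needs a stoichiometric auxiliary and several redox and protection steps. Cutting only C3–C3a leaves the stereochemical problem unsolved. The boron ligand is chosen with care: pinacol esters of β-substituted alkenylboron ate complexes tend to hand an organic group directly to palladium, so the alkenyl boron is carried as the ester of cis-1,2-dimethylacenaphthene-1,2-diol 4, written B(mac) below, for which the conjunctive pathway is established with β-substituents. The forward reaction must add ring B and ring A anti across the (E)-alkene, which is exactly the relationship that two retentive steps turn into the trans ring, and the ligand on palladium must choose the alkene face.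

**7 from 2, 5 and 4; 2 from 1; 4 from 3.** The C–B bond is cut by syn hydroboration of the silylated propargyl alcohol 2 with catecholborane 5. The B–O bonds come from ester exchange with diol 4, itself made by twofold methyl addition to acenaphthoquinone 3. Catecholborane is preferred to pinacolborane because its ester exchanges with 4 in the same flask.

**15 from 9; 9 from 8.** The C–Li bond comes from bromine–lithium exchange on the silylated bromophenol 9, made from commercial 4-bromo-2,6-dimethoxyphenol 8.

**14 from 12; 12 from 10.** The C–F bond is cut back to the phenol C–O bond (deoxyfluorination through the aryl fluorosulfonate 13) and the nitrile back to the aldehyde of 5-bromovanillin 10. That starting material already has bromine, oxygen and methoxy on adjacent carbons with the carbon substituent para to the oxygen. The forward fluorination has to work at a carbon flanked by two ortho substituents, helped by the para nitrile.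

## Roads not taken

**Alternative 1:** The cut is C3–C3a, made by a 1,2-shift of ring A. The (2S)-flavanone A2 (6-bromo-8-methoxy, ring B as its pivalate) would be treated with PhI(OAc)2 and H2SO4 in trimethyl orthoformate. Trivalent iodine attacks the enol ether at C3, ring A migrates from the carbonyl carbon to C3 with reductive loss of the iodine, and the six-membered ring contracts to the trans ester A1. The ester would become the CH2OH arm and the bromide would take the propenoate by a Heck reaction.
- Merits: only one stereocentre (C2 of A2) has to be set and C3 follows from it; no organolithium or chiral ferrocenyl ligand is needed; the end game from the bromide is a step shorter than nitrile reduction plus condensation.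
- Weak points: ring B is a trioxygenated arene, and with electron-rich C2 aryl groups the competing shift of ring B from C2 to C3 and simple dehydrogenation of the heterocycle are the classical diversions, which the pivalate can only damp. Ring A, the group that must migrate, is deactivated by bromine. The strongly acidic medium can reversibly open the pyranone ring of A2 or ionise C2, and either erodes the one stereocentre on which everything rests. A stoichiometric oxidant also meets three electron-rich rings.
- Comparison: in reagent cost and end-game length this road is the better one. Its stereochemical outcome depends on migratory aptitudes and on C2 surviving acid, whereas the chosen plan fixes both centres in one catalytic, non-acidic step by a stereospecific mechanism.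

**Alternative 2:** The cuts are O1–C2 and C2–C3, a four-plus-one annulation in which C2 arrives as a sulfonium ylide carbon. Cs2CO3 would eliminate sulfinate from the phenol sulfone A4 to give the ortho-quinone methide A5, and would deprotonate the ring B benzylsulfonium salt A6, built on a C2-symmetric chiral thiolane and used as whichever enantiomer delivers the (2S,3R) product. Conjugate addition forms C2–C3, and the phenoxide then displaces the sulfide at C2 to give the trans dihydrobenzofuran A3.
- Merits: very convergent; the ring and both stereocentres arise in one metal-free operation; trans selectivity is inherent in the closure of the betaine; the C5 bromide again allows a direct Heck end game.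
- Weak points: A5 carries a CH2OSi group on its methide carbon and can tautomerise to the ortho-hydroxystyrene before the ylide arrives. Aryl-stabilised ylides are less disciplined than ester- or keto-stabilised ones. Enantiocontrol would rest on a stoichiometric chiral sulfide whose performance with this ylide class is not established. Both partners need several steps each.
- Comparison: in convergence and in the number of steps after ring formation this road is at least as good. The chosen plan sets against it a catalytic source of chirality with precedent for this class of alkenyl borate, and a relative configuration that follows from alkene geometry instead of having to be found.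

**Alternative 3:** At the ring-forming stage only O1–C7a is cut. C2–C3 is made earlier by an auxiliary-controlled syn aldol reaction (Evans type) between ring A and ring B building blocks, followed by reductive removal of the auxiliary and silylation to the fluoro alcohol A8. KN(SiMe3)2 then converts the C2 hydroxyl into its alkoxide, which displaces the fluoride ortho to the side chain and para to the nitrile to give A7.
- Merits: every step is textbook chemistry; the syn aldol reliably gives the relative and absolute configuration needed; the ring closure is the same retentive displacement that the chosen plan uses in step 9.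
- Weak points: a stoichiometric auxiliary; an arylacetic acid with the fluoro/methoxy/cyano pattern that must first be made by an extra C–C bond formation; attachment and removal of the auxiliary and a selective protection, about five more steps in the longest line. The benzyl ether of A7 must also be hydrogenolysed before the alkene exists, in the presence of a nitrile and a benzylic C–O bond.
- Comparison: in certainty this road is better than the chosen one, and a silyl-protected version of it is held in reserve for the key step. The chosen plan sets against it that the same type of acyclic intermediate is reached from three simple pieces in one catalytic step, with no auxiliary and a shorter longest line.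

Key step: step 7

Remark: the ligand meant in step 7 is (Rp,Rp)-Mandyphos, 1,1'-bis[bis(4-methoxy-3,5-dimethylphenyl)phosphino]-2,2'-bis[(S)-α-(dimethylamino)benzyl]ferrocene; it is assumed, by analogy with known couplings of this ligand class, to place palladium on the Si face of the silyloxymethyl-bearing alkene carbon, and its equally available mirror image would be used if the sense proved opposite.

## Route

**Step 1**
Reactants: 1 prop-2-yn-1-ol
Product: 2 triisopropyl(prop-2-yn-1-yloxy)silane
Conditions: i-Pr3SiCl, imidazole, CH2Cl2, 0 °C to rt
Reagents that add atoms: chlorotriisopropylsilane, CC(C)[Si](Cl)(C(C)C)C(C)C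
Why: Imidazole-assisted silylation of a primary alcohol; the bulky triisopropylsilyl group is chosen because it resists base, oxygen-to-oxygen transfer and β-elimination at palladium in the later steps.

**Step 2**
Reactants: 3 acenaphthylene-1,2-dione (acenaphthoquinone)
Product: 4 cis-1,2-dimethyl-1,2-dihydroacenaphthylene-1,2-diol (meso)
Conditions: AlMe3 (excess), toluene, 0 °C to rt; then 1 M HCl
Reagents that add atoms: trimethylaluminium, C[Al](C)C
Why: Twofold 1,2-addition of methylaluminium to the 1,2-dione; the second methyl group should enter anti to the bulky aluminium alkoxide formed first, which places the two oxygens cis, and since only the cis diol can bridge one boron atom, any trans isomer is removed by crystallisation and cannot enter step 3.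

**Step 3**
Reactants: 2 triisopropyl(prop-2-yn-1-yloxy)silane, 5 catecholborane, 4 cis-1,2-dimethyl-1,2-dihydroacenaphthylene-1,2-diol
Product: 7 triisopropyl{[(E)-3-(6b,9a-dimethyl-6b,9a-dihydroacenaphtho[1,2-d][1,3,2]dioxaborol-8-yl)prop-2-en-1-yl]oxy}silane [the (E)-alkenyl B(mac) ester], via (E)-alkenyl catechol boronate 6 (not isolated)
Conditions: 5, dicyclohexylborane (cat.), THF, rt; then 4, rt
Reagents that add atoms: none
Why: Syn hydroboration of the terminal alkyne places boron on the terminal carbon and gives the (E)-alkenyl catechol ester, whose labile B–O bonds exchange with the preorganised ditertiary cis diol to give the chromatography-stable B(mac) ester (alkyne hydroboration followed by boronic ester exchange).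

**Step 4**
Reactants: 8 4-bromo-2,6-dimethoxyphenol
Product: 9 (4-bromo-2,6-dimethoxyphenoxy)triisopropylsilane
Conditions: i-Pr3SiCl, imidazole, DMF, 50 °C
Reagents that add atoms: chlorotriisopropylsilane, CC(C)[Si](Cl)(C(C)C)C(C)C
Why: Silylation of a hindered phenol; the aryl silyl ether, shielded by two ortho methoxy groups, should survive organolithium, alkoxide, hydride and amine conditions and falls with the other silyl ether in the last step.

**Step 5**
Reactants: 10 5-bromovanillin (3-bromo-4-hydroxy-5-methoxybenzaldehyde)
Product: 12 3-bromo-4-hydroxy-5-methoxybenzonitrile, via aldoxime 11 (not isolated)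
Conditions: NH2OH·HCl, HCO2Na, HCO2H, reflux
Reagents that add atoms: hydroxylamine hydrochloride, Cl.NO
Why: One-pot oximation and dehydration of the oxime in hot formic acid, a standard aldehyde-to-nitrile conversion that tolerates free phenols of the vanillin type.

**Step 6**
Reactants: 12 3-bromo-4-hydroxy-5-methoxybenzonitrile
Product: 14 3-bromo-4-fluoro-5-methoxybenzonitrile, via aryl fluorosulfonate 13 (not isolated)
Conditions: SO2F2, NMe4F, DMF, rt to 80 °C
Reagents that add atoms: tetramethylammonium fluoride, C[N+](C)(C)C.[F-]; sulfuryl fluoride, O=S(=O)(F)F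
Why: Deoxyfluorination of a phenol through its aryl fluorosulfonate: the phenoxide is sulfonylated by SO2F2 and fluoride then displaces fluorosulfate at the ipso carbon by nucleophilic aromatic substitution, which the para nitrile and the two inductively withdrawing ortho substituents favour.

**Step 7**
Reactants: 9 (4-bromo-2,6-dimethoxyphenoxy)triisopropylsilane, 7 (E)-alkenyl B(mac) ester, 14 3-bromo-4-fluoro-5-methoxybenzonitrile
Product: 17 3-{(1S,2R)-1-[3,5-dimethoxy-4-(triisopropylsilyloxy)phenyl]-1-(6b,9a-dimethyl-6b,9a-dihydroacenaphtho[1,2-d][1,3,2]dioxaborol-8-yl)-3-(triisopropylsilyloxy)propan-2-yl}-4-fluoro-5-methoxybenzonitrile, via aryllithium 15 (not isolated), via lithium borate complex 16 (not isolated)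
Conditions: 9, t-BuLi (2 equiv), Et2O, −78 °C; 7, −78 °C to rt; solvent to THF; 14, Pd(OAc)2 (cat.), (Rp,Rp)-Mandyphos (cat.), KOSO2CF3, 60 °C
Reagents that add atoms: none
Why: Zerovalent palladium, formed in situ from Pd(OAc)2 and the bisphosphine, inserts into the C–Br bond of 14, and loss of bromide to potassium (KBr precipitates) leaves a cationic aryl complex of divalent palladium that binds the alkene of borate 16. This π-activation triggers a 1,2-metallate shift in which ring B moves from boron to the boron-bearing carbon on the face opposite palladium while palladium becomes σ-bonded to the neighbouring carbon, and C–C reductive elimination with retention then joins ring A to that carbon; the closest known reaction type is the palladium/Mandyphos-catalysed conjunctive cross-coupling of β-substituted alkenylboron ate complexes carrying the mac diol with aryl electrophiles. No ring is closed in this step. The relative configuration of the two new stereocentres (C1 and C2 of the propane chain, the later C2 and C3) follows from the (E)-geometry of 7 through stereospecific anti addition of the two arenes, which is the arrangement that the retentive steps 8 and 9 convert into the trans ring. The absolute configuration is set by the chiral bisphosphine, which must place palladium on the Si face of the silyloxymethyl-bearing alkene carbon to give (1S,2R). The step needs chemoselectivity for the metallate shift over direct transfer of an organic group from boron to palladium, which the hindered mac diol on boron secures where a pinacol ester would not, and over β-elimination of hydride or silyloxide from the alkylpalladium intermediate, which fast reductive elimination at the bisphosphine complex and the poor leaving ability of the triisopropylsilyloxy group should suppress. Site selectivity (C–Br before C–F) is inherent, and because 15 is consumed completely in forming 16 before 14 is added, the nitrile never meets a free organolithium.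

**Step 8**
Reactants: 17 boronic ester from step 7
Product: 18 3-{(1S,2R)-1-[3,5-dimethoxy-4-(triisopropylsilyloxy)phenyl]-1-hydroxy-3-(triisopropylsilyloxy)propan-2-yl}-4-fluoro-5-methoxybenzonitrile
Conditions: NaBO3·4H2O, THF/H2O, rt
Reagents that add atoms: sodium perborate, [Na+].[O-]OB=O
Why: Oxidation of a secondary boronic ester: the peroxide adds to boron and carbon migrates from boron to oxygen with retention, so C1 keeps its configuration; the mild perborate is chosen over alkaline hydrogen peroxide to spare the nitrile and the aryl silyl ether.

**Step 9**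
Reactants: 18 (1S,2R)-fluoro alcohol
Product: 19 (2S,3R)-2-[3,5-dimethoxy-4-(triisopropylsilyloxy)phenyl]-7-methoxy-3-[(triisopropylsilyloxy)methyl]-2,3-dihydro-1-benzofuran-5-carbonitrile
Conditions: KN(SiMe3)2, THF, 0 °C to rt
Reagents that add atoms: none
Why: Intramolecular nucleophilic aromatic substitution (5-exo closure onto C7a): the potassium alkoxide attacks the C–F carbon ortho to the side chain and para to the nitrile, which stabilises the anionic intermediate; no bond to either stereocentre is broken, so the anti adduct gives the trans (2S,3R) ring.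

**Step 10**
Reactants: 19 dihydrobenzofuran nitrile
Product: 21 (2S,3R)-2-[3,5-dimethoxy-4-(triisopropylsilyloxy)phenyl]-7-methoxy-3-[(triisopropylsilyloxy)methyl]-2,3-dihydro-1-benzofuran-5-carbaldehyde, via N-aluminated aldimine 20 (not isolated)
Conditions: i-Bu2AlH, toluene, −78 °C; then aq. KNaC4H4O6, rt
Reagents that add atoms: water, O
Why: A single hydride adds to the nitrile to give an N-aluminated aldimine that is stable at low temperature and is hydrolysed to the aldehyde on aqueous work-up; silyl and aryl ethers are inert to the reagent.

**Step 11**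
Reactants: 21 dihydrobenzofuran aldehyde
Product: 23 (E)-3-{(2S,3R)-2-[3,5-dimethoxy-4-(triisopropylsilyloxy)phenyl]-7-methoxy-3-[(triisopropylsilyloxy)methyl]-2,3-dihydro-1-benzofuran-5-yl}prop-2-enoic acid, via arylidenemalonic acid 22 (not isolated)
Conditions: CH2(CO2H)2, pyridine, piperidine (cat.), 90 °C
Reagents that add atoms: malonic acid, O=C(O)CC(=O)O
Why: Knoevenagel–Doebner condensation: amine-catalysed condensation with malonic acid followed by decarboxylation in pyridine gives the thermodynamically favoured (E)-cinnamic acid; with the ring B phenol still silylated, C2–O1 cannot open through a quinone methide in the hot amine.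

**Step 12**
Reactants: 23 bis-silyl propenoic acid
Product: 24 (E)-3-[(2S,3R)-2-(4-hydroxy-3,5-dimethoxyphenyl)-3-(hydroxymethyl)-7-methoxy-2,3-dihydro-1-benzofuran-5-yl]prop-2-enoic acid
Conditions: Bu4NF, THF, 0 °C to rt; then 1 M HCl to pH 3
Reagents that add atoms: none
Why: Fluoride-driven cleavage of both Si–O bonds (formation of the strong Si–F bond) frees the phenol and the primary alcohol in one operation; low temperature and prompt acidification keep the phenoxide from opening the ring, and neither stereocentre is touched.

## Compound list

1 | prop-2-yn-1-ol | OCC#C | starting material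
2 | triisopropyl(prop-2-yn-1-yloxy)silane | C#CCO[Si](C(C)C)(C(C)C)C(C)C | intermediate
3 | acenaphthylene-1,2-dione (acenaphthoquinone) | O=C1C(=O)c2cccc3cccc1c23 | starting material
4 | cis-1,2-dimethyl-1,2-dihydroacenaphthylene-1,2-diol (meso, 1R,2S) | C[C@]1(O)c2cccc3cccc(c23)[C@@]1(C)O | intermediate
5 | catecholborane (2H-1,3,2-benzodioxaborole) | B1Oc2ccccc2O1 | starting material
6 | 2-[(E)-3-(triisopropylsilyloxy)prop-1-en-1-yl]-1,3,2-benzodioxaborole | CC(C)[Si](C(C)C)(C(C)C)OC/C=C/B1Oc2ccccc2O1 | intermediate
7 | triisopropyl{[(E)-3-(6b,9a-dimethyl-6b,9a-dihydroacenaphtho[1,2-d][1,3,2]dioxaborol-8-yl)prop-2-en-1-yl]oxy}silane (cis-fused, from meso diol 4) | CC(C)[Si](C(C)C)(C(C)C)OC/C=C/B1O[C@@]2(C)c3cccc4cccc(c34)[C@@]2(C)O1 | intermediate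
8 | 4-bromo-2,6-dimethoxyphenol | COc1cc(Br)cc(OC)c1O | starting material
9 | (4-bromo-2,6-dimethoxyphenoxy)triisopropylsilane | COc1cc(Br)cc(OC)c1O[Si](C(C)C)(C(C)C)C(C)C | intermediate
10 | 5-bromovanillin (3-bromo-4-hydroxy-5-methoxybenzaldehyde) | COc1cc(C=O)cc(Br)c1O | starting material
11 | (E)-3-bromo-4-hydroxy-5-methoxybenzaldehyde oxime | COc1cc(/C=N/O)cc(Br)c1O | intermediate
12 | 3-bromo-4-hydroxy-5-methoxybenzonitrile | COc1cc(C#N)cc(Br)c1O | intermediate
13 | 2-bromo-4-cyano-6-methoxyphenyl sulfurofluoridate | COc1cc(C#N)cc(Br)c1OS(=O)(=O)F | intermediate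
14 | 3-bromo-4-fluoro-5-methoxybenzonitrile | COc1cc(C#N)cc(Br)c1F | intermediate
15 | [3,5-dimethoxy-4-(triisopropylsilyloxy)phenyl]lithium | [Li]c1cc(OC)c(O[Si](C(C)C)(C(C)C)C(C)C)c(OC)c1 | intermediate
16 | lithium [3,5-dimethoxy-4-(triisopropylsilyloxy)phenyl][(E)-3-(triisopropylsilyloxy)prop-1-en-1-yl]borate of diol 4 (boron configuration unspecified) | [Li+].COc1cc([B-]2(/C=C/CO[Si](C(C)C)(C(C)C)C(C)C)O[C@@]3(C)c4cccc5cccc(c45)[C@@]3(C)O2)cc(OC)c1O[Si](C(C)C)(C(C)C)C(C)C | intermediate
17 | 3-{(1S,2R)-1-[3,5-dimethoxy-4-(triisopropylsilyloxy)phenyl]-1-(6b,9a-dimethyl-6b,9a-dihydroacenaphtho[1,2-d][1,3,2]dioxaborol-8-yl)-3-(triisopropylsilyloxy)propan-2-yl}-4-fluoro-5-methoxybenzonitrile | COc1cc([C@H]([C@@H](CO[Si](C(C)C)(C(C)C)C(C)C)c2cc(C#N)cc(OC)c2F)B2O[C@@]3(C)c4cccc5cccc(c45)[C@@]3(C)O2)cc(OC)c1O[Si](C(C)C)(C(C)C)C(C)C | intermediate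
18 | 3-{(1S,2R)-1-[3,5-dimethoxy-4-(triisopropylsilyloxy)phenyl]-1-hydroxy-3-(triisopropylsilyloxy)propan-2-yl}-4-fluoro-5-methoxybenzonitrile | COc1cc([C@H]([C@@H](CO[Si](C(C)C)(C(C)C)C(C)C)c2cc(C#N)cc(OC)c2F)O)cc(OC)c1O[Si](C(C)C)(C(C)C)C(C)C | intermediate
19 | (2S,3R)-2-[3,5-dimethoxy-4-(triisopropylsilyloxy)phenyl]-7-methoxy-3-[(triisopropylsilyloxy)methyl]-2,3-dihydro-1-benzofuran-5-carbonitrile | COc1cc([C@H]2Oc3c(OC)cc(C#N)cc3[C@@H]2CO[Si](C(C)C)(C(C)C)C(C)C)cc(OC)c1O[Si](C(C)C)(C(C)C)C(C)C | intermediate
20 | N-[bis(2-methylpropyl)alumanyl]-1-{(2S,3R)-2-[3,5-dimethoxy-4-(triisopropylsilyloxy)phenyl]-7-methoxy-3-[(triisopropylsilyloxy)methyl]-2,3-dihydro-1-benzofuran-5-yl}methanimine | COc1cc([C@H]2Oc3c(OC)cc(C=N[Al](CC(C)C)CC(C)C)cc3[C@@H]2CO[Si](C(C)C)(C(C)C)C(C)C)cc(OC)c1O[Si](C(C)C)(C(C)C)C(C)C | intermediate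
21 | (2S,3R)-2-[3,5-dimethoxy-4-(triisopropylsilyloxy)phenyl]-7-methoxy-3-[(triisopropylsilyloxy)methyl]-2,3-dihydro-1-benzofuran-5-carbaldehyde | COc1cc([C@H]2Oc3c(OC)cc(C=O)cc3[C@@H]2CO[Si](C(C)C)(C(C)C)C(C)C)cc(OC)c1O[Si](C(C)C)(C(C)C)C(C)C | intermediate
22 | 2-({(2S,3R)-2-[3,5-dimethoxy-4-(triisopropylsilyloxy)phenyl]-7-methoxy-3-[(triisopropylsilyloxy)methyl]-2,3-dihydro-1-benzofuran-5-yl}methylidene)propanedioic acid | COc1cc([C@H]2Oc3c(OC)cc(C=C(C(=O)O)C(=O)O)cc3[C@@H]2CO[Si](C(C)C)(C(C)C)C(C)C)cc(OC)c1O[Si](C(C)C)(C(C)C)C(C)C | intermediate
23 | (E)-3-{(2S,3R)-2-[3,5-dimethoxy-4-(triisopropylsilyloxy)phenyl]-7-methoxy-3-[(triisopropylsilyloxy)methyl]-2,3-dihydro-1-benzofuran-5-yl}prop-2-enoic acid | COc1cc([C@H]2Oc3c(OC)cc(/C=C/C(=O)O)cc3[C@@H]2CO[Si](C(C)C)(C(C)C)C(C)C)cc(OC)c1O[Si](C(C)C)(C(C)C)C(C)C | intermediate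
24 | (E)-3-[(2S,3R)-2-(4-hydroxy-3,5-dimethoxyphenyl)-3-(hydroxymethyl)-7-methoxy-2,3-dihydro-1-benzofuran-5-yl]prop-2-enoic acid | COc1cc([C@H]2Oc3c(OC)cc(/C=C/C(=O)O)cc3[C@@H]2CO)cc(OC)c1O | target

## Step count and risks

Total step count: 12 (three branches converging in step 7).
Longest linear sequence: 8 steps (steps 1, 3, 7, 8, 9, 10, 11, 12; the branch from 10 through steps 5 and 6 is equally long).

**Step 7 (key step).** The most likely failures are:
- direct transfer of ring B or of the alkenyl group from boron to palladium outrunning the metallate shift;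
- β-elimination of the silyloxy group or of hydride from the alkylpalladium intermediate;
- inhibition of the cationic pathway by bromide;
- weak facial discrimination with an ortho-fluorinated, nitrile-bearing arylpalladium species.

Fallback, setting out from 14 and 9 and returning at 18:
- Palladium-catalysed coupling of 14 with BrZnCH2CO2t-Bu [Pd2(dba)3, P(t-Bu)3, THF] should give tert-butyl 2-(5-cyano-2-fluoro-3-methoxyphenyl)acetate F1.
- CF3CO2H cleaves the ester to 2-(5-cyano-2-fluoro-3-methoxyphenyl)acetic acid F2.
- Its mixed pivalic anhydride acylates lithiated (S)-4-benzyl-1,3-oxazolidin-2-one to give 3-{2-[(4S)-4-benzyl-2-oxo-1,3-oxazolidin-3-yl]-2-oxoethyl}-4-fluoro-5-methoxybenzonitrile F3.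
- In parallel, bromine–lithium exchange on 9 and quenching with DMF gives 3,5-dimethoxy-4-(triisopropylsilyloxy)benzaldehyde F4.
- The dibutylboron enolate of F3 (Bu2BOSO2CF3, i-Pr2NEt) adds to F4 in an Evans syn aldol reaction to give 3-{(2S,3S)-1-[(4S)-4-benzyl-2-oxo-1,3-oxazolidin-3-yl]-3-[3,5-dimethoxy-4-(triisopropylsilyloxy)phenyl]-3-hydroxy-1-oxopropan-2-yl}-4-fluoro-5-methoxybenzonitrile F5.
- LiBH4 removes the auxiliary to give 3-{(1S,2R)-1-[3,5-dimethoxy-4-(triisopropylsilyloxy)phenyl]-1,3-dihydroxypropan-2-yl}-4-fluoro-5-methoxybenzonitrile F6.
- Silylation of the primary hydroxyl (i-Pr3SiCl, imidazole) returns 18.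

**Step 6.** Substitution at the doubly ortho-substituted ipso carbon may be slow, so that fluoride attack at sulfur simply returns phenol 12.

Fallback, setting out from 12 and returning at 19; it closes O1–C2 instead of O1–C7a and therefore also replaces step 9:
- 12 is protected (MeOCH2Cl, i-Pr2NEt) as 3-bromo-5-methoxy-4-(methoxymethoxy)benzonitrile F7.
- F7 takes the place of 14 towards borate 16 under the conditions of step 7 and should give 3-{(1S,2R)-1-[3,5-dimethoxy-4-(triisopropylsilyloxy)phenyl]-1-(6b,9a-dimethyl-6b,9a-dihydroacenaphtho[1,2-d][1,3,2]dioxaborol-8-yl)-3-(triisopropylsilyloxy)propan-2-yl}-5-methoxy-4-(methoxymethoxy)benzonitrile F8.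
- NaBO3·4H2O oxidises it to 3-{(1S,2R)-1-[3,5-dimethoxy-4-(triisopropylsilyloxy)phenyl]-1-hydroxy-3-(triisopropylsilyloxy)propan-2-yl}-5-methoxy-4-(methoxymethoxy)benzonitrile F9.
- CF3CO2H in CH2Cl2 at 0 °C then removes the acetal and ionises the electron-rich benzylic alcohol; the freed phenol captures the cation on the face away from the C3 substituent, so C3 steers the closure to trans 19.

**Step 3.** Regiocontrol in the hydroboration of the propargylic ether may be incomplete, or the ester exchange may stall and the alkenyl boron may be lost by protodeboronation on purification.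

Fallback, setting out from 2 and 9 and returning at 16; the ate complex is assembled with the roles of the partners reversed:
- Hydrozirconation of 2 with Cp2Zr(H)Cl followed by iodine gives triisopropyl{[(E)-3-iodoprop-2-en-1-yl]oxy}silane F10.
- 9 is lithiated to 15, borylated with B(Oi-Pr)3 and esterified with 4 to give 8-[3,5-dimethoxy-4-(triisopropylsilyloxy)phenyl]-6b,9a-dimethyl-6b,9a-dihydroacenaphtho[1,2-d][1,3,2]dioxaborole F11.
- Iodine–lithium exchange on F10 (t-BuLi, Et2O, −78 °C) gives [(E)-3-(triisopropylsilyloxy)prop-1-en-1-yl]lithium F12, which adds to F11 to form the same borate 16.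

**Step 12.** Once the phenoxide is free in basic fluoride, the C2–O1 bond may open through the para-quinone methide (epimerisation at C2 or decomposition), or the primary silyl ether may be cleaved incompletely.

Fallback, setting out from 21 and returning at 24:
- Both silyl groups are removed at the aldehyde stage under buffered acidic fluoride (HF·pyridine, THF) to give (2S,3R)-2-(4-hydroxy-3,5-dimethoxyphenyl)-3-(hydroxymethyl)-7-methoxy-2,3-dihydro-1-benzofuran-5-carbaldehyde F13.
- The Knoevenagel–Doebner condensation of step 11, which tolerates free phenols, is then run on F13 and gives 24 directly, so the last step is a condensation and not a desilylation.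

## Further compounds

F1 | step 7 | tert-butyl 2-(5-cyano-2-fluoro-3-methoxyphenyl)acetate | COc1cc(C#N)cc(CC(=O)OC(C)(C)C)c1F
F2 | step 7 | 2-(5-cyano-2-fluoro-3-methoxyphenyl)acetic acid | COc1cc(C#N)cc(CC(=O)O)c1F
F3 | step 7 | 3-{2-[(4S)-4-benzyl-2-oxo-1,3-oxazolidin-3-yl]-2-oxoethyl}-4-fluoro-5-methoxybenzonitrile | COc1cc(C#N)cc(CC(=O)N2[C@@H](Cc3ccccc3)COC2=O)c1F
F4 | step 7 | 3,5-dimethoxy-4-(triisopropylsilyloxy)benzaldehyde | COc1cc(C=O)cc(OC)c1O[Si](C(C)C)(C(C)C)C(C)C
F5 | step 7 | 3-{(2S,3S)-1-[(4S)-4-benzyl-2-oxo-1,3-oxazolidin-3-yl]-3-[3,5-dimethoxy-4-(triisopropylsilyloxy)phenyl]-3-hydroxy-1-oxopropan-2-yl}-4-fluoro-5-methoxybenzonitrile | COc1cc([C@H]([C@@H](C(=O)N3[C@@H](Cc4ccccc4)COC3=O)c2cc(C#N)cc(OC)c2F)O)cc(OC)c1O[Si](C(C)C)(C(C)C)C(C)C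
F6 | step 7 | 3-{(1S,2R)-1-[3,5-dimethoxy-4-(triisopropylsilyloxy)phenyl]-1,3-dihydroxypropan-2-yl}-4-fluoro-5-methoxybenzonitrile | COc1cc([C@H]([C@@H](CO)c2cc(C#N)cc(OC)c2F)O)cc(OC)c1O[Si](C(C)C)(C(C)C)C(C)C
F7 | step 6 | 3-bromo-5-methoxy-4-(methoxymethoxy)benzonitrile | COCOc1c(Br)cc(C#N)cc1OC
F8 | step 6 | 3-{(1S,2R)-1-[3,5-dimethoxy-4-(triisopropylsilyloxy)phenyl]-1-(6b,9a-dimethyl-6b,9a-dihydroacenaphtho[1,2-d][1,3,2]dioxaborol-8-yl)-3-(triisopropylsilyloxy)propan-2-yl}-5-methoxy-4-(methoxymethoxy)benzonitrile | COc1cc([C@H]([C@@H](CO[Si](C(C)C)(C(C)C)C(C)C)c2cc(C#N)cc(OC)c2OCOC)B2O[C@@]3(C)c4cccc5cccc(c45)[C@@]3(C)O2)cc(OC)c1O[Si](C(C)C)(C(C)C)C(C)C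
F9 | step 6 | 3-{(1S,2R)-1-[3,5-dimethoxy-4-(triisopropylsilyloxy)phenyl]-1-hydroxy-3-(triisopropylsilyloxy)propan-2-yl}-5-methoxy-4-(methoxymethoxy)benzonitrile | COc1cc([C@H]([C@@H](CO[Si](C(C)C)(C(C)C)C(C)C)c2cc(C#N)cc(OC)c2OCOC)O)cc(OC)c1O[Si](C(C)C)(C(C)C)C(C)C
F10 | step 3 | triisopropyl{[(E)-3-iodoprop-2-en-1-yl]oxy}silane | CC(C)[Si](C(C)C)(C(C)C)OC/C=C/I
F11 | step 3 | 8-[3,5-dimethoxy-4-(triisopropylsilyloxy)phenyl]-6b,9a-dimethyl-6b,9a-dihydroacenaphtho[1,2-d][1,3,2]dioxaborole | COc1cc(B2O[C@@]3(C)c4cccc5cccc(c45)[C@@]3(C)O2)cc(OC)c1O[Si](C(C)C)(C(C)C)C(C)C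
F12 | step 3 | [(E)-3-(triisopropylsilyloxy)prop-1-en-1-yl]lithium | [Li]/C=C/CO[Si](C(C)C)(C(C)C)C(C)C
F13 | step 12 | (2S,3R)-2-(4-hydroxy-3,5-dimethoxyphenyl)-3-(hydroxymethyl)-7-methoxy-2,3-dihydro-1-benzofuran-5-carbaldehyde | COc1cc([C@H]2Oc3c(OC)cc(C=O)cc3[C@@H]2CO)cc(OC)c1O
A1 | alternative 1 | methyl (2S,3S)-5-bromo-2-[3,5-dimethoxy-4-(pivaloyloxy)phenyl]-7-methoxy-2,3-dihydro-1-benzofuran-3-carboxylate (trans) | COc1cc([C@H]2Oc3c(OC)cc(Br)cc3[C@@H]2C(=O)OC)cc(OC)c1OC(=O)C(C)(C)C
A2 | alternative 1 | (2S)-6-bromo-2-[3,5-dimethoxy-4-(pivaloyloxy)phenyl]-8-methoxy-2,3-dihydro-4H-chromen-4-one | O=C1C[C@@H](c2cc(OC)c(OC(=O)C(C)(C)C)c(OC)c2)Oc2c(OC)cc(Br)cc21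
A3 | alternative 2 | {[(2S,3R)-5-bromo-2-{4-[(tert-butyldimethylsilyl)oxy]-3,5-dimethoxyphenyl}-7-methoxy-2,3-dihydro-1-benzofuran-3-yl]methoxy}(tert-butyl)dimethylsilane (trans) | COc1cc([C@H]2Oc3c(OC)cc(Br)cc3[C@@H]2CO[Si](C)(C)C(C)(C)C)cc(OC)c1O[Si](C)(C)C(C)(C)C
A4 | alternative 2 | 4-bromo-2-{2-[(tert-butyldimethylsilyl)oxy]-1-[(4-methylphenyl)sulfonyl]ethyl}-6-methoxyphenol (racemic) | COc1cc(Br)cc(C(CO[Si](C)(C)C(C)(C)C)S(=O)(=O)c2ccc(C)cc2)c1O
A5 | alternative 2 | 4-bromo-6-{2-[(tert-butyldimethylsilyl)oxy]ethylidene}-2-methoxycyclohexa-2,4-dien-1-one (ortho-quinone methide) | O=C1C(OC)=CC(Br)=CC1=CCO[Si](C)(C)C(C)(C)C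
A6 | alternative 2 | 1-{4-[(tert-butyldimethylsilyl)oxy]-3,5-dimethoxybenzyl}-trans-2,5-dimethylthiolan-1-ium trifluoromethanesulfonate (one enantiomer; the structure does not show the hand of the thiolane) | CC1CCC(C)[S+]1Cc1cc(OC)c(O[Si](C)(C)C(C)(C)C)c(OC)c1.[O-]S(=O)(=O)C(F)(F)F
A7 | alternative 3 | (2S,3R)-2-[4-(benzyloxy)-3,5-dimethoxyphenyl]-7-methoxy-3-{[(triisopropylsilyl)oxy]methyl}-2,3-dihydro-1-benzofuran-5-carbonitrile (trans) | COc1cc([C@H]2Oc3c(OC)cc(C#N)cc3[C@@H]2CO[Si](C(C)C)(C(C)C)C(C)C)cc(OC)c1OCc1ccccc1
A8 | alternative 3 | 3-{(1S,2R)-1-[4-(benzyloxy)-3,5-dimethoxyphenyl]-1-hydroxy-3-[(triisopropylsilyl)oxy]propan-2-yl}-4-fluoro-5-methoxybenzonitrile | COc1cc([C@H]([C@@H](CO[Si](C(C)C)(C(C)C)C(C)C)c2cc(C#N)cc(OC)c2F)O)cc(OC)c1OCc1ccccc1
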